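**Plan**

- Retrosynthesis: remove the three O-protecting groups, then cut C3–C4 of the lactone ring (ring B) to reach a 1-chloroalkyl 2-(chloromethyl)benzoate. Cut its acyl O–C3 and C3–Cl bonds to an aldehyde and a 2-(chloromethyl)benzoyl chloride (from the phthalide), and cut the side chain at C3′–C4′ (alkyne alkylation).
- Forward: the chain is made first (alkylation of (S)-oct-1-yn-3-ol, alkyne zipper to the chain end, benzylation, anti-Markovnikov hydration). The aldehyde is then taken up by the opened phthalide and ring B closes in the last step but one; in effect the aldehyde carbon is spliced into the O–CH2 bond of a five-membered lactone to give the six-membered one.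
- Enabling feature: C3 of ring B sits on the lactone oxygen O2 and C4 is benzylic on C4a of ring A, with C1(=O) between them. Both carbons can therefore be carried as C–Cl bonds that give stabilised radicals or organonickel species, and the C1 carbonyl can bind nickel beside C3.
- Stereochemistry: C6′ (S) comes from commercial (S)-oct-1-yn-3-ol and is carried unchanged. C3 (R) is set in the ring closure by a chiral nickel catalyst, from a mixture of C3-epimeric chlorides.

Key step: step 7

Assumption: 5,7-dimethoxyphthalide (10) is taken as a purchasable building block, and the (S,S) hand of the ligand in step 7 is provisional, the antipode being used if a first trial shows it is the one that leads to 3R.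

**Step 1**
Reactants: 1 (S)-oct-1-yn-3-ol; 2 1-bromobutane
Product: 4 (S)-dodec-5-yn-7-ol, via dilithium alkynolate 3 (not isolated)
Conditions: n-BuLi (2.2 equiv), THF, −78 → −20 °C; then 2, DMPU, −20 → 20 °C; then H2O
Reagents that add atoms: none
Why: Acetylide alkylation of the alkoxide/acetylide dianion occurs at carbon with a primary bromide, and the carbinol centre is not involved, so S is retained.

**Step 2**
Reactants: 4 (S)-dodec-5-yn-7-ol
Product: 6 (S)-dodec-1-yn-7-ol, via dipotassium alkynolate 5 (not isolated)
Conditions: KH, H2N(CH2)3NH2 (gives KNH(CH2)3NH2), 0 → 20 °C; then H2O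
Reagents that add atoms: none
Why: In this alkyne zipper isomerisation the triple bond moves through allene and propargyl anion equilibria away from the alkoxide-bearing carbon to the chain end, where formation of the terminal acetylide drives it, and the adjacent alkoxide shields C7 from deprotonation so the S centre should be kept.

**Step 3**
Reactants: 6 (S)-dodec-1-yn-7-ol
Product: 8 (S)-7-(benzyloxy)dodec-1-yne, via sodium alkoxide 7 (not isolated)
Conditions: NaH (1.1 equiv), DMF, 0 °C; then BnBr, 0 → 20 °C
Reagents that add atoms: benzyl bromide, BrCc1ccccc1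
Why: Williamson etherification of the secondary alkoxide proceeds at oxygen and leaves the C–O bond of the stereocentre untouched.

**Step 4**
Reactants: 8 (S)-7-(benzyloxy)dodec-1-yne
Product: 9 (S)-7-(benzyloxy)dodecanal
Conditions: [CpRu(MeCN)3]PF6 (2 mol %), 5,5′-bis(trifluoromethyl)-2,2′-bipyridine (2 mol %), NMP/H2O 4:1, 25 °C
Reagents that add atoms: water, O
Why: Ruthenium-catalysed anti-Markovnikov hydration of a terminal alkyne through a vinylidene complex should give the aldehyde directly and is inert towards the benzyl ether.

**Step 5**
Reactants: 10 5,7-dimethoxyphthalide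
Product: 11 2-(chloromethyl)-4,6-dimethoxybenzoyl chloride
Conditions: SOCl2 (1.5 equiv), BF3·OEt2 (5 mol %), BnEt3NCl (5 mol %), xylene, 100 °C; volatiles removed under vacuum
Reagents that add atoms: thionyl chloride, O=S(Cl)Cl
Why: This is the standard chlorinative ring opening of a phthalide, in which chloride attacks the benzylic CH2–O carbon of the Lewis-acid-activated lactone in an SN2 reaction and SOCl2 converts the released carboxylate into the acyl chloride.

**Step 6**
Reactants: 9 (S)-7-(benzyloxy)dodecanal; 11 2-(chloromethyl)-4,6-dimethoxybenzoyl chloride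
Product: 12 (7S)-7-(benzyloxy)-1-chlorododecyl 2-(chloromethyl)-4,6-dimethoxybenzoate (both C1 epimers)
Conditions: ZnCl2 (3 mol %), CH2Cl2, −20 → 0 °C; filtered through Celite under argon and used at once
Reagents that add atoms: none
Why: ZnCl2-catalysed addition of an acyl chloride across an aldehyde C=O (1-chloroalkyl ester formation) is general for enolisable aliphatic aldehydes; it creates the future C3 as a roughly equal mixture of epimers, which does not matter because step 7 is stereoconvergent.

**Step 7**
Reactants: 12 (7S)-7-(benzyloxy)-1-chlorododecyl 2-(chloromethyl)-4,6-dimethoxybenzoate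
Product: 13 (3R)-3-[(6S)-6-(benzyloxy)undecyl]-6,8-dimethoxy-3,4-dihydro-1H-isochromen-1-one
Conditions: NiBr2(glyme) (10 mol %), (S,S)-2,2′-(propane-2,2-diyl)bis(4-phenyl-4,5-dihydrooxazole) (12 mol %), Mn powder (3 equiv), THF/DMA 4:1, 0 °C, slow addition of 12 (final 0.01 M)
Reagents that add atoms: none
Why: Proposed new method: zerovalent nickel bound to the chiral bis(oxazoline) adds oxidatively to the benzylic C–Cl bond, a monovalent nickel species abstracts chlorine from the 1-chloroalkyl ester to give a planar α-acyloxyalkyl radical at C3 that is captured at the benzylnickel centre, and C–C reductive elimination from the resulting nickelacycle of trivalent nickel forms the C3–C4 bond while Mn returns the catalyst. The closest known reaction type is the nickel/bis(oxazoline)-catalysed enantioconvergent alkyl–alkyl coupling of racemic 1-haloalkyl esters with alkylzinc or alkylnickel partners, together with asymmetric reductive cross-electrophile couplings of benzylic chlorides; the new element is the ring-closing variant with both carbons as chlorides. Ring B, the six-membered lactone, closes by reductive elimination from a seven-membered nickelacycle, formally a 6-exo-tet closure at C3 with the leaving chloride outside the ring. The C3 stereocentre is set by the chiral ligand in the radical-capture and reductive-elimination sequence, so both C3 epimers of 12 should converge on 3R, while the remote 6S centre is untouched and too far away to bias it. The step needs intramolecular cross-coupling to win over intermolecular homocoupling, hydrodechlorination and β-hydride loss, and the tether, high dilution with slow addition, the radical-stabilised character of both carbons and binding of the C1 carbonyl to nickel beside C3 are expected to secure this.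

**Step 8**
Reactants: 13 (3R)-3-[(6S)-6-(benzyloxy)undecyl]-6,8-dimethoxy-3,4-dihydro-1H-isochromen-1-one
Product: 14 (3R)-6,8-dihydroxy-3-[(6S)-6-hydroxyundecyl]-3,4-dihydro-1H-isochromen-1-one
Conditions: BBr3 (6 equiv), CH2Cl2, −78 → 0 °C; then H2O
Reagents that add atoms: none
Why: BBr3 ether cleavage should remove both aryl methyl ethers (the C8 ether helped by chelation to the lactone carbonyl) and split the secondary benzyl ether at the benzyl–oxygen bond, so the 6S carbinol keeps its configuration and the lactone and C3 are not touched at low temperature.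

**Compound list**

1 | (S)-oct-1-yn-3-ol | CCCCC[C@H](O)C#C | starting material
2 | 1-bromobutane | CCCCBr | starting material
3 | dilithium salt of 1 (lithium alkoxide and lithium acetylide) | CCCCC[C@H]([O-])C#[C-].[Li+].[Li+] | intermediate
4 | (S)-dodec-5-yn-7-ol | CCCCC[C@H](O)C#CCCCC | intermediate
5 | dipotassium salt of 6 (potassium alkoxide and terminal potassium acetylide) | CCCCC[C@H]([O-])CCCCC#[C-].[K+].[K+] | intermediate
6 | (S)-dodec-1-yn-7-ol | CCCCC[C@H](O)CCCCC#C | intermediate
7 | sodium alkoxide of 6 | CCCCC[C@H]([O-])CCCCC#C.[Na+] | intermediate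
8 | (S)-7-(benzyloxy)dodec-1-yne | CCCCC[C@H](OCc1ccccc1)CCCCC#C | intermediate
9 | (S)-7-(benzyloxy)dodecanal | CCCCC[C@H](OCc1ccccc1)CCCCCC=O | intermediate
10 | 5,7-dimethoxyphthalide (5,7-dimethoxy-2-benzofuran-1(3H)-one) | COc1cc2COC(=O)c2c(OC)c1 | starting material
11 | 2-(chloromethyl)-4,6-dimethoxybenzoyl chloride | COc1cc(CCl)c(C(Cl)=O)c(OC)c1 | intermediate
12 | (7S)-7-(benzyloxy)-1-chlorododecyl 2-(chloromethyl)-4,6-dimethoxybenzoate, both C1 epimers | CCCCC[C@H](OCc1ccccc1)CCCCCC(Cl)OC(=O)c1c(CCl)cc(OC)cc1OC | intermediate
13 | (3R)-3-[(6S)-6-(benzyloxy)undecyl]-6,8-dimethoxy-3,4-dihydro-1H-isochromen-1-one | CCCCC[C@H](OCc1ccccc1)CCCCC[C@@H]1Cc2cc(OC)cc(OC)c2C(=O)O1 | intermediate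
14 | (3R)-6,8-dihydroxy-3-[(6S)-6-hydroxyundecyl]-3,4-dihydro-1H-isochromen-1-one | CCCCC[C@H](O)CCCCC[C@@H]1Cc2cc(O)cc(O)c2C(=O)O1 | target

**Totals**

Total step count: 8. Longest linear sequence: 7 steps (steps 1, 2, 3, 4, 6, 7 and 8, from (S)-oct-1-yn-3-ol); step 5 is a one-step side branch.

**Steps most likely to fail**

Step 7. The ester has to leave its preferred extended conformation for the s-cis arrangement that ring B requires, so ring closure may be slow. Intermolecular coupling to dimers and oligomers, reduction of either C–Cl bond, β-hydride loss to an enol ester or ionisation of the 1-chloroalkyl ester could then take over, and facial discrimination in the radical capture may be poor. The fallback uses known chemistry, sets out from 9 and comes back at 13. Wittig methylenation of 9 (MePPh3Br, KHMDS, THF) would give (8S)-8-(benzyloxy)tridec-1-ene F1. Epoxidation with mCPBA would give 2-[(6S)-6-(benzyloxy)undecyl]oxirane F2 as both oxirane epimers. Hydrolytic kinetic resolution with (R,R)-(salen)Co(OAc), the acetate complex of trivalent cobalt, and 0.55 equiv of water is expected to hydrolyse the 2S epimer and leave (2R)-2-[(6S)-6-(benzyloxy)undecyl]oxirane F3. Opening of F3 at the CH2 terminus with (3,5-dimethoxyphenyl)magnesium bromide and catalytic CuI would give (2R,8S)-8-(benzyloxy)-1-(3,5-dimethoxyphenyl)tridecan-2-ol F4, with the carbinol configuration untouched. NBS in MeCN should brominate the ring ortho to the side chain and para to a methoxy group to give (2R,8S)-8-(benzyloxy)-1-(2-bromo-3,5-dimethoxyphenyl)tridecan-2-ol F5. Carbonylative lactonisation (Pd(OAc)2, dppf, CO, Et3N, toluene, 100 °C) would then close ring B through the C1–O2 bond to 13.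

Step 5. The electron-rich ring may suffer electrophilic attack by sulfur species, Friedel–Crafts self-benzylation by the product under Lewis acid at 100 °C, or partial O-demethylation. The fallback opens the lactone with a soft nucleophile at room temperature; it sets out from 10 and comes back at 13. Iodotrimethylsilane (CH2Cl2, 25 °C) would silylate the lactone carbonyl and deliver iodide to the benzylic carbon to give trimethylsilyl 2-(iodomethyl)-4,6-dimethoxybenzoate F6. Oxalyl chloride with catalytic DMF (CH2Cl2, 0 °C) should convert the silyl ester directly into 2-(iodomethyl)-4,6-dimethoxybenzoyl chloride F7. Addition of F7 to 9 under the conditions of step 6 would give (7S)-7-(benzyloxy)-1-chlorododecyl 2-(iodomethyl)-4,6-dimethoxybenzoate F8, which is cyclised under the conditions of step 7, the benzylic iodide serving in place of the chloride, to give 13.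

Step 8. The boron alkoxide formed from the side-chain oxygen may be converted into the secondary bromide with loss of the 6S centre, the lactone may be cleaved at its alkyl–oxygen bond on warming, or the C6 methyl ether may be cleaved incompletely. The fallback separates the two deprotections and masks the alcohol; it sets out from 13 and comes back at 14. Hydrogenolysis (H2, Pd/C, EtOAc) would give (3R)-3-[(6S)-6-hydroxyundecyl]-6,8-dimethoxy-3,4-dihydro-1H-isochromen-1-one F9. Acetylation (Ac2O, pyridine) would give (6S)-1-[(3R)-6,8-dimethoxy-1-oxo-3,4-dihydro-1H-isochromen-3-yl]undecan-6-yl acetate F10, in which no boron alkoxide can form. BBr3 (CH2Cl2, −78 → 0 °C) should then give (6S)-1-[(3R)-6,8-dihydroxy-1-oxo-3,4-dihydro-1H-isochromen-3-yl]undecan-6-yl acetate F11. Mild methanolysis (K2CO3, MeOH, 0 °C, then dilute HCl to re-close any opened lactone) would give 14.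

**Further compounds**

F1 | step 7 | (8S)-8-(benzyloxy)tridec-1-ene | CCCCC[C@H](OCc1ccccc1)CCCCCC=C
F2 | step 7 | 2-[(6S)-6-(benzyloxy)undecyl]oxirane, both oxirane epimers | CCCCC[C@H](OCc1ccccc1)CCCCCC1CO1
F3 | step 7 | (2R)-2-[(6S)-6-(benzyloxy)undecyl]oxirane | CCCCC[C@H](OCc1ccccc1)CCCCC[C@@H]1CO1
F4 | step 7 | (2R,8S)-8-(benzyloxy)-1-(3,5-dimethoxyphenyl)tridecan-2-ol | CCCCC[C@H](OCc1ccccc1)CCCCC[C@@H](O)Cc1cc(OC)cc(OC)c1
F5 | step 7 | (2R,8S)-8-(benzyloxy)-1-(2-bromo-3,5-dimethoxyphenyl)tridecan-2-ol | CCCCC[C@H](OCc1ccccc1)CCCCC[C@@H](O)Cc1cc(OC)cc(OC)c1Br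
F6 | step 5 | trimethylsilyl 2-(iodomethyl)-4,6-dimethoxybenzoate | COc1cc(CI)c(C(=O)O[Si](C)(C)C)c(OC)c1
F7 | step 5 | 2-(iodomethyl)-4,6-dimethoxybenzoyl chloride | COc1cc(CI)c(C(Cl)=O)c(OC)c1
F8 | step 5 | (7S)-7-(benzyloxy)-1-chlorododecyl 2-(iodomethyl)-4,6-dimethoxybenzoate, both C1 epimers | CCCCC[C@H](OCc1ccccc1)CCCCCC(Cl)OC(=O)c1c(CI)cc(OC)cc1OC
F9 | step 8 | (3R)-3-[(6S)-6-hydroxyundecyl]-6,8-dimethoxy-3,4-dihydro-1H-isochromen-1-one | CCCCC[C@H](O)CCCCC[C@@H]1Cc2cc(OC)cc(OC)c2C(=O)O1
F10 | step 8 | (6S)-1-[(3R)-6,8-dimethoxy-1-oxo-3,4-dihydro-1H-isochromen-3-yl]undecan-6-yl acetate | CCCCC[C@H](OC(C)=O)CCCCC[C@@H]1Cc2cc(OC)cc(OC)c2C(=O)O1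
F11 | step 8 | (6S)-1-[(3R)-6,8-dihydroxy-1-oxo-3,4-dihydro-1H-isochromen-3-yl]undecan-6-yl acetate | CCCCC[C@H](OC(C)=O)CCCCC[C@@H]1Cc2cc(O)cc(O)c2C(=O)O1
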